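## Retrosynthetic overview

1. The target is traced back to its bis-MOM ether, and the C5–CH2 bond is cut (Negishi coupling) into a 5-bromo-2,3-dihydrobenzofuran and an alkylzinc made from (R)-limonene, which supplies the (R) centre and both 1,1-disubstituted alkenes.
2. The dihydrofuran ring is the only ring formed in the route (rings A and B are bought as arenes). It is closed by making the C3–C2 bond in an enantioselective cobalt-porphyrin carbene-radical 1,5-C–H alkylation of an aryl aldehyde tosylhydrazone.
3. Enabling feature: C3 is a benzylic CH2 on C3a, and C2–H lies α to the ring oxygen O1 on the neighbouring C7a, so a carbene at C3 and the O–CH2 hydrogen are 1,5-related through O1. C2 with its 2-hydroxypropan-2-yl group is ring-opened 2,2-dimethyloxirane, and the C7 aroyl group and the free C5–H steer the abstraction away from the C4 methoxy group.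
4. The aldehyde precursor comes from a symmetrical 2,6-dihydroxy-4-methoxybenzophenone (Friedel–Crafts acylation, chelation-controlled demethylation) by mono-formylation, site-selective MOM protection and phenol alkylation.

Key step: step 7

Remark on the chemistry: (4R)-limonene 1,2-oxide is sold as a cis/trans mixture; both diastereomers converge on the same keto-aldehyde, so the mixture is assumed to be used. For step 7 the antipode of the porphyrin ligand that delivers (S) at C2 is assumed to be chosen after a trial run.

## Route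

Step 1
Reactants: 1 1,3,5-trimethoxybenzene; 2 3-(benzyloxy)benzoyl chloride
Product: 3 [3-(benzyloxy)phenyl](2,4,6-trimethoxyphenyl)methanone
Conditions: AlCl3 (1.2 equiv), CH2Cl2, 0 °C
Reagents that add atoms: none
Why: Friedel–Crafts acylation of the highly activated arene at one of its three equivalent positions, the ketone product being deactivated toward a second acylation.

Step 2
Reactants: 3 [3-(benzyloxy)phenyl](2,4,6-trimethoxyphenyl)methanone
Product: 4 (2,6-dihydroxy-4-methoxyphenyl)(3-hydroxyphenyl)methanone
Conditions: BCl3 (6 equiv), pentamethylbenzene (3 equiv), CH2Cl2, −78 °C to rt; aqueous work-up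
Reagents that add atoms: none
Why: Chelation-directed ether cleavage, in which BCl3 held by the ketone oxygen should cleave both ortho methyl ethers and the benzyl ether (benzyl cation trapped by pentamethylbenzene) while the para methoxy group, which cannot chelate, is retained.

Step 3
Reactants: 4 (2,6-dihydroxy-4-methoxyphenyl)(3-hydroxyphenyl)methanone
Product: 5 2,4-dihydroxy-3-(3-hydroxybenzoyl)-6-methoxybenzaldehyde
Conditions: POCl3 (1.3 equiv), DMF (3 equiv), MeCN, 0 °C to rt; then H2O, 50 °C
Reagents that add atoms: N,N-dimethylformamide, CN(C)C=O; water, O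
Why: Vilsmeier–Haack formylation at one of the two equivalent free positions of the phloroglucinol-type ring A, which is far more nucleophilic than ring B and is deactivated toward a second formylation by the new aldehyde.

Step 4
Reactants: 5 2,4-dihydroxy-3-(3-hydroxybenzoyl)-6-methoxybenzaldehyde
Product: 6 2-hydroxy-6-methoxy-4-(methoxymethoxy)-3-[3-(methoxymethoxy)benzoyl]benzaldehyde
Conditions: MOMCl (2.3 equiv), K2CO3, acetone, 0 to 40 °C
Reagents that add atoms: chloromethyl methyl ether, COCCl
Why: Williamson-type ether formation, in which the ring-B phenol and the C4–OH (more acidic through the para formyl group, less hindered) should react before the C2–OH, which is flanked by both carbonyl groups and held in the hydrogen bond to the aldehyde.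

Step 5
Reactants: 6 2-hydroxy-6-methoxy-4-(methoxymethoxy)-3-[3-(methoxymethoxy)benzoyl]benzaldehyde; 7 2,2-dimethyloxirane
Product: 8 2-(2-hydroxy-2-methylpropoxy)-6-methoxy-4-(methoxymethoxy)-3-[3-(methoxymethoxy)benzoyl]benzaldehyde
Conditions: Cs2CO3 (0.3 equiv), nBu4NI (0.1 equiv), the epoxide in tenfold excess, DMF, 90 °C, sealed tube
Reagents that add atoms: none
Why: Base-catalysed epoxide opening, the phenoxide attacking the unsubstituted CH2 terminus (SN2 at the less hindered carbon) to give the tertiary alcohol directly in an addition that joins all atoms of both reactants, with no stereocentre formed.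

Step 6
Reactants: 8 2-(2-hydroxy-2-methylpropoxy)-6-methoxy-4-(methoxymethoxy)-3-[3-(methoxymethoxy)benzoyl]benzaldehyde
Product: 9 N'-[(E)-{2-(2-hydroxy-2-methylpropoxy)-6-methoxy-4-(methoxymethoxy)-3-[3-(methoxymethoxy)benzoyl]phenyl}methylidene]-4-methylbenzenesulfonohydrazide
Conditions: TsNHNH2 (1.05 equiv), MeOH, rt
Reagents that add atoms: p-toluenesulfonohydrazide, Cc1ccc(cc1)S(=O)(=O)NN
Why: Condensation of the aldehyde with the hydrazide, the di-ortho-substituted diaryl ketone being too hindered and too electron-rich to compete.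

Step 7
Reactants: 9 N'-[(E)-{2-(2-hydroxy-2-methylpropoxy)-6-methoxy-4-(methoxymethoxy)-3-[3-(methoxymethoxy)benzoyl]phenyl}methylidene]-4-methylbenzenesulfonohydrazide
Product: 11 [(2S)-2-(2-hydroxypropan-2-yl)-4-methoxy-6-(methoxymethoxy)-2,3-dihydro-1-benzofuran-7-yl][3-(methoxymethoxy)phenyl]methanone, via aryldiazomethane 10 (not isolated)
Conditions: Cs2CO3 (2 equiv), [Co(P*)] (3 mol %; P* = dianion of 5,15-bis(3,5-di-tert-butylphenyl)-10,20-bis[2,6-bis(2,2-dimethylcyclopropane-1-carboxamido)phenyl]porphyrin, whichever antipode gives (S)-11), 1,4-dioxane, 50 °C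
Reagents that add atoms: none
Why: Cs2CO3 converts 9 by Bamford–Stevens loss of sulfinate into aryldiazomethane 10, which the divalent cobalt porphyrin (a metalloradical) should trap with loss of N2 as a trivalent cobalt carbene radical centred on the future C3. This radical abstracts a hydrogen atom from the O–CH2 group through a six-membered transition state (1,5-hydrogen atom transfer), and the resulting α-aryloxy radical at C2 closes the five-membered ring by intramolecular homolytic substitution at the cobalt–C3 bond, which forms the C3–C2 bond and releases divalent cobalt. The closest known reaction types are the enantioselective cobalt-porphyrin 1,5-C–H alkylation of aryl aldehyde tosylhydrazones carrying an ortho heteroatom tether (2-substituted indolines) and the metalloporphyrin carbene C–H insertion of 2-alkoxyaryl tosylhydrazones to 2,3-dihydrobenzofurans. The C2 stereocentre is set in the ring-closing substitution inside the amide-lined chiral cavity of the D2-symmetric porphyrin, whose N–H groups can hydrogen-bond to the substrate oxygens and orient the prochiral radical. The step needs site selectivity for the secondary O–CH2 over the C4 methoxy group, which is also a 1,5-partner: the weaker secondary α-oxy C–H, the C7 aroyl group that forces O–CH2 out of the ring plane toward C3, and the free C5 position toward which the methoxy methyl turns should secure it. It also needs the cyclisation to outrun carbene dimerisation and azine formation (slow release of 10, encumbered cavity) and to leave the free tertiary alcohol, the diaryl ketone and the MOM ethers untouched.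

Step 8
Reactants: 11 [(2S)-2-(2-hydroxypropan-2-yl)-4-methoxy-6-(methoxymethoxy)-2,3-dihydro-1-benzofuran-7-yl][3-(methoxymethoxy)phenyl]methanone
Product: 12 [(2S)-5-bromo-2-(2-hydroxypropan-2-yl)-4-methoxy-6-(methoxymethoxy)-2,3-dihydro-1-benzofuran-7-yl][3-(methoxymethoxy)phenyl]methanone
Conditions: NBS (1.05 equiv), MeCN, 0 °C, dark
Reagents that add atoms: N-bromosuccinimide, O=C1CCC(=O)N1Br
Why: Electrophilic aromatic bromination at C5, the only unsubstituted position of ring A and activated by three oxygen substituents, whereas ring B carries the deactivating ketone.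

Step 9
Reactants: 13 (4R)-1-methyl-4-(prop-1-en-2-yl)-7-oxabicyclo[4.1.0]heptane ((+)-limonene 1,2-oxide, cis/trans mixture)
Product: 14 (3R)-6-oxo-3-(prop-1-en-2-yl)heptanal
Conditions: H5IO6 (1.1 equiv), THF/H2O, 0 °C to rt
Reagents that add atoms: water, O
Why: Periodic acid hydrolyses the epoxide to the diol and cleaves it (Malaprade glycol cleavage) without touching the isopropenyl group, and the stereocentre of limonene, remote from the reacting carbons, is carried over unchanged.

Step 10
Reactants: 14 (3R)-6-oxo-3-(prop-1-en-2-yl)heptanal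
Product: 15 (3R)-6-oxo-3-(prop-1-en-2-yl)heptanoic acid
Conditions: NaClO2, NaH2PO4, 2-methylbut-2-ene, tBuOH/H2O, 0 °C to rt
Reagents that add atoms: sodium chlorite, [Na+].[O-]Cl=O
Why: Pinnick oxidation of the aldehyde, with 2-methylbut-2-ene scavenging HOCl so that the isopropenyl group survives; the stereocentre is β to the carbonyl and cannot epimerise.

Step 11
Reactants: 15 (3R)-6-oxo-3-(prop-1-en-2-yl)heptanoic acid
Product: 16 (3R)-6-methyl-3-(prop-1-en-2-yl)hept-6-enoic acid
Conditions: Ph3PCH3Br (3 equiv), KOtBu (3 equiv), THF, 0 °C to rt; acidic work-up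
Reagents that add atoms: methyltriphenylphosphonium bromide, C[P+](c1ccccc1)(c1ccccc1)c1ccccc1.[Br-]
Why: Wittig methylenation of the methyl ketone with excess ylide (the first equivalent only deprotonates the acid), at a centre that is not α to any carbonyl group.

Step 12
Reactants: 16 (3R)-6-methyl-3-(prop-1-en-2-yl)hept-6-enoic acid
Product: 18 (3S)-3-(iodomethyl)-2,6-dimethylhepta-1,6-diene, via Barton ester 17 (not isolated)
Conditions: N-hydroxypyridine-2-thione (1.1 equiv), DCC (1.1 equiv), DMAP (cat.), CH2Cl2, rt, dark; then CHI3 (2 equiv), tungsten lamp, reflux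
Reagents that add atoms: iodoform, IC(I)I
Why: Barton decarboxylative iodination, in which the primary radical formed after loss of CO2 should abstract iodine from iodoform faster than it cyclises onto the 1,1-disubstituted alkenes (slow radical clock at a disubstituted alkene carbon), the β-stereocentre being untouched.

Step 13
Reactants: 12 [(2S)-5-bromo-2-(2-hydroxypropan-2-yl)-4-methoxy-6-(methoxymethoxy)-2,3-dihydro-1-benzofuran-7-yl][3-(methoxymethoxy)phenyl]methanone; 18 (3S)-3-(iodomethyl)-2,6-dimethylhepta-1,6-diene
Product: 20 [(2S)-2-(2-hydroxypropan-2-yl)-4-methoxy-6-(methoxymethoxy)-5-[(2R)-5-methyl-2-(prop-1-en-2-yl)hex-5-en-1-yl]-2,3-dihydro-1-benzofuran-7-yl][3-(methoxymethoxy)phenyl]methanone, via alkylzinc iodide 19 (not isolated)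
Conditions: the iodide (2.5 equiv relative to the aryl bromide), Zn dust (activated), LiCl, THF, 40 °C; then the aryl bromide, Pd(OAc)2 (3 mol %), SPhos (6 mol %), THF, rt to 50 °C
Reagents that add atoms: none
Why: Negishi coupling, in which zinc insertion gives the primary alkylzinc 19 and zerovalent palladium with the bulky biaryl phosphine should couple it with the di-ortho-substituted aryl bromide faster than β-hydride elimination, the ketone, tertiary alcohol and MOM ethers tolerating the organozinc.

Step 14
Reactants: 20 [(2S)-2-(2-hydroxypropan-2-yl)-4-methoxy-6-(methoxymethoxy)-5-[(2R)-5-methyl-2-(prop-1-en-2-yl)hex-5-en-1-yl]-2,3-dihydro-1-benzofuran-7-yl][3-(methoxymethoxy)phenyl]methanone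
Product: 21 [(2S)-6-hydroxy-2-(2-hydroxypropan-2-yl)-4-methoxy-5-[(2R)-5-methyl-2-(prop-1-en-2-yl)hex-5-en-1-yl]-2,3-dihydro-1-benzofuran-7-yl](3-hydroxyphenyl)methanone (CNP0263422.2)
Conditions: p-TsOH·H2O (0.3 equiv), MeOH, 40 °C, quenched with NaHCO3 at full conversion
Reagents that add atoms: none
Why: Acid-catalysed transacetalisation should remove both phenolic MOM groups (the C6 ether assisted by the neighbouring ketone) under conditions mild enough to spare the tertiary alcohol and the 1,1-disubstituted alkenes.

## Compound list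

1 | 1,3,5-trimethoxybenzene | COc1cc(OC)cc(OC)c1 | starting material
2 | 3-(benzyloxy)benzoyl chloride | O=C(Cl)c1cccc(OCc2ccccc2)c1 | starting material
3 | [3-(benzyloxy)phenyl](2,4,6-trimethoxyphenyl)methanone | COc1cc(OC)c(C(=O)c2cccc(OCc3ccccc3)c2)c(OC)c1 | intermediate
4 | (2,6-dihydroxy-4-methoxyphenyl)(3-hydroxyphenyl)methanone | COc1cc(O)c(C(=O)c2cccc(O)c2)c(O)c1 | intermediate
5 | 2,4-dihydroxy-3-(3-hydroxybenzoyl)-6-methoxybenzaldehyde | COc1cc(O)c(C(=O)c2cccc(O)c2)c(O)c1C=O | intermediate
6 | 2-hydroxy-6-methoxy-4-(methoxymethoxy)-3-[3-(methoxymethoxy)benzoyl]benzaldehyde | COCOc1cc(OC)c(C=O)c(O)c1C(=O)c1cccc(OCOC)c1 | intermediate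
7 | 2,2-dimethyloxirane | CC1(C)CO1 | starting material
8 | 2-(2-hydroxy-2-methylpropoxy)-6-methoxy-4-(methoxymethoxy)-3-[3-(methoxymethoxy)benzoyl]benzaldehyde | COCOc1cc(OC)c(C=O)c(OCC(C)(C)O)c1C(=O)c1cccc(OCOC)c1 | intermediate
9 | N'-[(E)-{2-(2-hydroxy-2-methylpropoxy)-6-methoxy-4-(methoxymethoxy)-3-[3-(methoxymethoxy)benzoyl]phenyl}methylidene]-4-methylbenzenesulfonohydrazide | COCOc1cc(OC)c(/C=N/NS(=O)(=O)c2ccc(C)cc2)c(OCC(C)(C)O)c1C(=O)c1cccc(OCOC)c1 | intermediate
10 | [3-(diazomethyl)-2-(2-hydroxy-2-methylpropoxy)-4-methoxy-6-(methoxymethoxy)phenyl][3-(methoxymethoxy)phenyl]methanone | COCOc1cc(OC)c(C=[N+]=[N-])c(OCC(C)(C)O)c1C(=O)c1cccc(OCOC)c1 | intermediate (not isolated)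
11 | [(2S)-2-(2-hydroxypropan-2-yl)-4-methoxy-6-(methoxymethoxy)-2,3-dihydro-1-benzofuran-7-yl][3-(methoxymethoxy)phenyl]methanone | COCOc1cc(OC)c2C[C@@H](C(C)(C)O)Oc2c1C(=O)c1cccc(OCOC)c1 | intermediate
12 | [(2S)-5-bromo-2-(2-hydroxypropan-2-yl)-4-methoxy-6-(methoxymethoxy)-2,3-dihydro-1-benzofuran-7-yl][3-(methoxymethoxy)phenyl]methanone | COCOc1c(Br)c(OC)c2C[C@@H](C(C)(C)O)Oc2c1C(=O)c1cccc(OCOC)c1 | intermediate
13 | (4R)-1-methyl-4-(prop-1-en-2-yl)-7-oxabicyclo[4.1.0]heptane ((+)-limonene 1,2-oxide, cis/trans mixture) | CC12OC1C[C@@H](CC2)C(C)=C | starting material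
14 | (3R)-6-oxo-3-(prop-1-en-2-yl)heptanal | O=CC[C@@H](CCC(C)=O)C(C)=C | intermediate
15 | (3R)-6-oxo-3-(prop-1-en-2-yl)heptanoic acid | OC(=O)C[C@@H](CCC(C)=O)C(C)=C | intermediate
16 | (3R)-6-methyl-3-(prop-1-en-2-yl)hept-6-enoic acid | OC(=O)C[C@@H](CCC(C)=C)C(C)=C | intermediate
17 | 2-thioxopyridin-1(2H)-yl (3R)-6-methyl-3-(prop-1-en-2-yl)hept-6-enoate | O=C(C[C@@H](CCC(C)=C)C(C)=C)ON1C=CC=CC1=S | intermediate (not isolated)
18 | (3S)-3-(iodomethyl)-2,6-dimethylhepta-1,6-diene | IC[C@@H](CCC(C)=C)C(C)=C | intermediate
19 | [(2S)-5-methyl-2-(prop-1-en-2-yl)hex-5-en-1-yl]zinc iodide | I[Zn]C[C@@H](CCC(C)=C)C(C)=C | intermediate (not isolated)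
20 | [(2S)-2-(2-hydroxypropan-2-yl)-4-methoxy-6-(methoxymethoxy)-5-[(2R)-5-methyl-2-(prop-1-en-2-yl)hex-5-en-1-yl]-2,3-dihydro-1-benzofuran-7-yl][3-(methoxymethoxy)phenyl]methanone | COCOc1c(C[C@@H](CCC(C)=C)C(C)=C)c(OC)c2C[C@@H](C(C)(C)O)Oc2c1C(=O)c1cccc(OCOC)c1 | intermediate
21 | [(2S)-6-hydroxy-2-(2-hydroxypropan-2-yl)-4-methoxy-5-[(2R)-5-methyl-2-(prop-1-en-2-yl)hex-5-en-1-yl]-2,3-dihydro-1-benzofuran-7-yl](3-hydroxyphenyl)methanone | C=C(C)CC[C@H](Cc1c(O)c(C(=O)c2cccc(O)c2)c2c(c1OC)C[C@@H](C(C)(C)O)O2)C(=C)C | target

## Step count and risks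

Total step count: 14. Longest linear sequence: 10 (steps 1 to 8, then 13 and 14); the side-chain branch (steps 9 to 12) is 4 steps.

Steps most likely to fail:

Step 7. Hydrogen-atom abstraction could take place from the C4 methoxy group instead of the O–CH2 group, the carbene could dimerise or form azine before it abstracts, or the facial discrimination in the radical ring closure could be poor. The fallback sets out from 6 and still closes the ring through the C3–C2 bond, but at the benzofuran oxidation level. Rap–Stoermer condensation of 6 with chloroacetone (K2CO3, DMF, 80 °C: O-alkylation, intramolecular aldol closure of C3–C2, dehydration) should give 1-{4-methoxy-6-(methoxymethoxy)-7-[3-(methoxymethoxy)benzoyl]-1-benzofuran-2-yl}ethan-1-one F1. MeMgBr (THF, −78 °C) should add to the unhindered methyl ketone in preference to the doubly ortho-shielded diaryl ketone to give [2-(2-hydroxypropan-2-yl)-4-methoxy-6-(methoxymethoxy)-1-benzofuran-7-yl][3-(methoxymethoxy)phenyl]methanone F2. Enantioselective hydrogenation of the furan C2=C3 bond (Ru(cod)(2-methylallyl)2, chiral N-heterocyclic carbene from 1,3-bis[1-(naphthalen-1-yl)ethyl]-4,5-dihydroimidazolium tetrafluoroborate, KOtBu, H2 40 bar, hexane) then comes back to the route at 11.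

Step 13. Oxidative addition and transmetalation at the electron-rich, di-ortho-substituted aryl bromide may be slow, so that protodehalogenation, β-hydride elimination with chain isomerisation, or protonolysis of the organozinc by the tertiary alcohol take over. The fallback changes the organometallic class and sets out from 18. Copper-catalysed borylation (CuI, PPh3, LiOMe, B2pin2, DMF, rt) should give 4,4,5,5-tetramethyl-2-[(2S)-5-methyl-2-(prop-1-en-2-yl)hex-5-en-1-yl]-1,3,2-dioxaborolane F3. B-alkyl Suzuki–Miyaura coupling of F3 with 12 (Pd(OAc)2, AntPhos, K3PO4, toluene/H2O, 100 °C) comes back to the route at 20.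

Step 5. Opening of the epoxide by the weakly nucleophilic phenoxide, which is flanked by two carbonyl groups, may be too slow, and prolonged heating could lead to loss of MOM groups or degradation of the aldehyde. The fallback sets out from 6 and uses a reactive allylic electrophile followed by alkene hydration. Alkylation with 3-bromo-2-methylprop-1-ene (K2CO3, DMF, 50 °C) should give 6-methoxy-4-(methoxymethoxy)-3-[3-(methoxymethoxy)benzoyl]-2-[(2-methylprop-2-en-1-yl)oxy]benzaldehyde F4. Mukaiyama hydration (Co(acac)2 cat., PhSiH3, O2, iPrOH/THF, rt) with Markovnikov selectivity comes back to the route at 8.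

Further compounds

F1 | step 7 | 1-{4-methoxy-6-(methoxymethoxy)-7-[3-(methoxymethoxy)benzoyl]-1-benzofuran-2-yl}ethan-1-one | COCOc1cc(OC)c2cc(C(C)=O)oc2c1C(=O)c1cccc(OCOC)c1
F2 | step 7 | [2-(2-hydroxypropan-2-yl)-4-methoxy-6-(methoxymethoxy)-1-benzofuran-7-yl][3-(methoxymethoxy)phenyl]methanone | COCOc1cc(OC)c2cc(C(C)(C)O)oc2c1C(=O)c1cccc(OCOC)c1
F3 | step 13 | 4,4,5,5-tetramethyl-2-[(2S)-5-methyl-2-(prop-1-en-2-yl)hex-5-en-1-yl]-1,3,2-dioxaborolane | CC1(C)OB(C[C@@H](CCC(C)=C)C(C)=C)OC1(C)C
F4 | step 5 | 6-methoxy-4-(methoxymethoxy)-3-[3-(methoxymethoxy)benzoyl]-2-[(2-methylprop-2-en-1-yl)oxy]benzaldehyde | COCOc1cc(OC)c(C=O)c(OCC(C)=C)c1C(=O)c1cccc(OCOC)c1
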